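The larch flask was charged with 0.400 M of Xa and 1.20 M of Xb, yet its [Xp] read 0.299 M at 22 h and 0.294 M at 37 h.

| setting | oak | larch | elm | birch |
|---|---|---|---|---|
| Xa | 0.400 M | 0.400 M | 0.400 M | 0.800 M |
| Xb | 0.400 M | 1.20 M | 0.400 M | 0.200 M |
| Xc | 0.0120 M | 0.0120 M | 0.0120 M | 0.0120 M |
| Xp |  |  | 0.200 M |  |
| time |  |  |  | 37 h |

| run | time / h | [Xp] / M |
|---|---|---|
| oak run | 1.5 | 0.032 |
| oak run | 2.5 | 0.032 |
| oak run | 4.3 | 0.053 |
| oak run | 7.4 | 0.088 |
| oak run | 13 | 0.128 |
| oak run | 22 | 0.163 |
| oak run | 37 | 0.194 |
| larch run | 1.5 | 0.054 |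
| larch run | 2.5 | 0.110 |
| larch run | 4.3 | 0.156 |
| larch run | 7.4 | 0.212 |
| larch run | 13 | 0.267 |
| larch run | 22 | 0.299 |
| larch run | 37 | 0.294 |
| elm run | 1.5 | 0.216 |
| elm run | 2.5 | 0.233 |
| elm run | 4.3 | 0.257 |
| elm run | 7.4 | 0.276 |
| elm run | 13 | 0.302 |
| elm run | 22 | 0.334 |
| elm run | 37 | 0.338 |

(readings scatter by 0.006 M)

- Overall: Xa + Xb -> Xp, with Xc as catalyst.
- Constant volume, constant temperature.
- An order is taken over about fifteen percent of the charge, up and down.

- reaction order in [Xb] at the outset, round the charge of the oak run, defined at two percent of the Xa turned into Xp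
- Xp in the birch run at 37 h, as a share of the Xa charged
- which of these the readings show (nothing beyond the main steps / the product kills the catalyst / the product decays / the catalyst dies in pairs)

I began with the bench rule, rate = k[Xa][Xb]. Tripling [Xb] took the oak reading of 0.053 M at 4.3 h to 0.156 M in larch, which reads as an order of 0.983. That larch reading, put through the integrated law, gave k = 0.103 M⁻¹ h⁻¹.

Then I counted half-lives. On the rule, larch is nearly pseudo-first-order in Xa, with [Xb] not below 0.800 M, so with that k a half-life lasts at most 8.40 h. The larch run then holds at least 4.41 of them. The rule therefore leaves at most 0.0189 M of Xa and calls for at least 0.381 M of Xp. The last reading reached a share of 0.772 of that, which is where the rule stopped working: 0.0871 M was missing.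

I supposed Xp itself was being lost. If that loss is first order in Xp, the area under the larch curve divided by the missing amount reads as 106 h, the lifetime of Xp.

Oak tested it. The same k reckons 0.242 M made in oak by 37 h, and taking off the area under the oak curve over that lifetime leaves 0.195 M, against a reading of 0.194 M.

In birch, Xb is the limiting reagent, its charge smaller than that of Xa, and [Xa] stays at or above 0.600 M. With the same k, a half-life of at most 11.2 h reckons at least 0.180 M made in birch by 37 h, before any loss. Its average portion sits for about 20.9 h, or 0.197 lifetimes, which leaves an estimated 0.148 M, or 18.5 % of the Xa charged. I committed to that figure and to decay of the product.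

The forecast gave order 1 (0.8 to 1.2), birch 20.4 % (18.5 % to 22.5 %), and the verdict the product kills the catalyst, on the ground that “Identical charges of catalyst dying differently means Xp kills it”. My birch figure stood lower.

The flask gave an order of 1.0, 18.0 % in birch, and the verdict the product decays.

    2 Xc ⇌ Xc2, settled at all times (7470 M⁻¹)
    Xc2 + Xa + Xb → Xp + Xc2 (17.39 M⁻² h⁻¹)
    Xp → L (0.009180 h⁻¹)

With the same amount made, the elm rate of product formation stood at 0.87 of the oak rate, 0.015 M h⁻¹. Elm was charged with 0.200 M of Xp that oak lacked, and at my lifetime that extra loses 1.88 mM h⁻¹, which puts the reckoned ratio at 0.875.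

All runs come from a simulation with constants of no real substance; scatter was added.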